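**Plan**

- Retrosynthesis first cuts the four O–CH3 bonds (para-methoxy of ring A, the three methoxy groups of ring E). It then traces all eight C(aryl)–OH bonds of rings A–D back to C(aryl)–CHO bonds in one Baeyer–Villiger (Dakin-type) operation.
- The feature that allows this: in each of rings A, B, C and D the carbon carrying the ether oxygen to the next ring sits between two C–OH carbons (eight in all). Carried as formyl carbons, they first activate that carbon for fluoride displacement and then become the hydroxyls.
- The four diaryl ether C–O bonds are cut one at a time (A–B first, D–E last), each between the ether oxygen and the formyl-flanked carbon.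
- Forward: a methyl-capped and an allyl-capped fluoro dialdehyde are made from 4-fluoro-3,5-dimethylphenol. The chain is joined E → D → C → B → A by four SNAr rounds, with allyl removal between rounds; no ring is formed at any stage.
- Stereochemistry: the target has no stereocentre and no stereogenic axis, so nothing needs to be set.

Key step: step 13

Assumption: rings are lettered A (2,4,6-trihydroxyphenoxy end) to E (3,4,5-trihydroxyphenyl end), and the mCPBA is dried and freed of water before use so that the aryl formates persist until the oxidant is destroyed.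

**Route**

Step 1
Reactants: 1 4-fluoro-3,5-dimethylphenol
Product: 2 4-fluoro-3,5-dimethylphenyl acetate
Conditions: Ac2O (1.2 equiv), pyridine (2 equiv), DMAP (cat.), CH2Cl2, 0 °C to rt
Reagents that add atoms: acetic anhydride, CC(=O)OC(C)=O
Why: DMAP-catalysed O-acetylation turns the strongly activating hydroxyl into an ester, so that the ring should resist electrophilic bromination in the next step.

Step 2
Reactants: 2 4-fluoro-3,5-dimethylphenyl acetate
Product: 3 3,5-bis(dibromomethyl)-4-fluorophenyl acetate
Conditions: NBS (4.6 equiv), AIBN (cat.), PhCF3, reflux, visible light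
Reagents that add atoms: N-bromosuccinimide, O=C1CCC(=O)N1Br
Why: Wohl–Ziegler radical bromination should take each benzylic methyl to the dibromomethyl stage, a third bromine being disfavoured sterically, while the acetoxy- and fluoro-substituted ring stays inert to bromine and HBr.

Step 3
Reactants: 3 3,5-bis(dibromomethyl)-4-fluorophenyl acetate
Product: 5 2-fluoro-5-hydroxybenzene-1,3-dicarbaldehyde, via 4-fluoro-3,5-diformylphenyl acetate 4 (not isolated)
Conditions: AgNO3 (4.2 equiv), acetone–H2O, reflux, dark; then 2 M aq. HCl, 50 °C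
Reagents that add atoms: water, O
Why: Silver-assisted hydrolysis of the two benzal bromides gives the dialdehyde, and the acidic medium then cleaves the aryl acetate without ever generating a phenoxide that could attack the activated C–F bond.

Step 4
Reactants: 5 2-fluoro-5-hydroxybenzene-1,3-dicarbaldehyde
Product: 6 2-fluoro-5-methoxybenzene-1,3-dicarbaldehyde
Conditions: MeI (3 equiv), K2CO3 (1.2 equiv), MeCN, rt
Reagents that add atoms: iodomethane, CI
Why: Williamson O-methylation of the acidic phenol at room temperature should be much faster than fluoride displacement by the weakly nucleophilic diformylphenoxide, which needs heat in a dipolar aprotic solvent.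

Step 5
Reactants: 5 2-fluoro-5-hydroxybenzene-1,3-dicarbaldehyde
Product: 7 5-(allyloxy)-2-fluorobenzene-1,3-dicarbaldehyde
Conditions: allyl bromide (2 equiv), K2CO3 (1.2 equiv), MeCN, rt
Reagents that add atoms: allyl bromide, C=CCBr
Why: Williamson O-allylation installs a tail protecting group that survives carbonate in DMF and is later removed under near-neutral palladium catalysis without touching aldehydes, methyl ethers or diaryl ethers.

Step 6
Reactants: 8 3,4,5-trimethoxyphenol; 7 5-(allyloxy)-2-fluorobenzene-1,3-dicarbaldehyde
Product: 9 5-(allyloxy)-2-(3,4,5-trimethoxyphenoxy)benzene-1,3-dicarbaldehyde (E–D dimer)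
Conditions: K2CO3 (1.5 equiv), 7 (1.1 equiv), DMF, 4 Å MS, 50 °C
Reagents that add atoms: none
Why: SNAr by addition–elimination, in which the electron-rich phenoxide adds to the fluorine-bearing carbon, the Meisenheimer complex is stabilised by both ortho formyl groups and fluoride leaves, the non-enolisable aldehydes tolerating carbonate.

Step 7
Reactants: 9 E–D dimer allyl ether
Product: 10 5-hydroxy-2-(3,4,5-trimethoxyphenoxy)benzene-1,3-dicarbaldehyde (E–D dimer phenol)
Conditions: Pd(PPh3)4 (5 mol %), HCO2H (3 equiv), Et3N (3 equiv), THF, 40 °C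
Reagents that add atoms: none
Why: Tsuji–Trost-type deallylation, in which zerovalent palladium ionises the allyl ether of the acidic phenol to a π-allyl complex that formate reduces to propene with loss of CO2, conditions that leave aldehydes and the activated diaryl ether alone.

Step 8
Reactants: 10 E–D dimer phenol; 7 5-(allyloxy)-2-fluorobenzene-1,3-dicarbaldehyde
Product: 11 5-(allyloxy)-2-[3,5-diformyl-4-(3,4,5-trimethoxyphenoxy)phenoxy]benzene-1,3-dicarbaldehyde (E–D–C trimer)
Conditions: Cs2CO3 (1.3 equiv), 7 (1.15 equiv), DMF, 4 Å MS, 60 °C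
Reagents that add atoms: none
Why: The same SNAr, now with a diformylphenoxide that is weaker but unhindered (its oxygen is para to the existing ether), and fluoride is a far better nucleofuge on the doubly activated carbon than the aryloxide already in the chain, so the existing ether should stay intact at this temperature.

Step 9
Reactants: 11 E–D–C trimer allyl ether
Product: 12 5-hydroxy-2-[3,5-diformyl-4-(3,4,5-trimethoxyphenoxy)phenoxy]benzene-1,3-dicarbaldehyde (E–D–C trimer phenol)
Conditions: Pd(PPh3)4 (5 mol %), HCO2H (3 equiv), Et3N (3 equiv), THF, 40 °C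
Reagents that add atoms: none
Why: Palladium-catalysed formate hydrogenolysis of the aryl allyl ether as in step 7, the four formyl groups being inert to the π-allyl and hydride intermediates of this cycle.

Step 10
Reactants: 12 E–D–C trimer phenol; 7 5-(allyloxy)-2-fluorobenzene-1,3-dicarbaldehyde
Product: 13 5-(allyloxy)-2-{3,5-diformyl-4-[3,5-diformyl-4-(3,4,5-trimethoxyphenoxy)phenoxy]phenoxy}benzene-1,3-dicarbaldehyde (E–D–C–B tetramer)
Conditions: Cs2CO3 (1.3 equiv), 7 (1.2 equiv), DMF, 4 Å MS, 60 °C
Reagents that add atoms: none
Why: A third SNAr round of the same kind, in which the reacting phenoxide has the same local environment as in step 8, so comparable reactivity is expected.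

Step 11
Reactants: 13 E–D–C–B tetramer allyl ether
Product: 14 5-hydroxy-2-{3,5-diformyl-4-[3,5-diformyl-4-(3,4,5-trimethoxyphenoxy)phenoxy]phenoxy}benzene-1,3-dicarbaldehyde (E–D–C–B tetramer phenol)
Conditions: Pd(PPh3)4 (5 mol %), HCO2H (3 equiv), Et3N (3 equiv), THF, 40 °C
Reagents that add atoms: none
Why: Palladium-catalysed formate hydrogenolysis of the aryl allyl ether as in steps 7 and 9.

Step 12
Reactants: 14 E–D–C–B tetramer phenol; 6 2-fluoro-5-methoxybenzene-1,3-dicarbaldehyde
Product: 15 5-methoxy-2-(3,5-diformyl-4-{3,5-diformyl-4-[3,5-diformyl-4-(3,4,5-trimethoxyphenoxy)phenoxy]phenoxy}phenoxy)benzene-1,3-dicarbaldehyde (pentamer octa-aldehyde)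
Conditions: Cs2CO3 (1.3 equiv), 6 (1.3 equiv), DMF, 4 Å MS, 60 °C
Reagents that add atoms: none
Why: A fourth SNAr round that caps the chain with ring A, whose para-methoxy group is carried on as a spectator.

Step 13
Reactants: 15 pentamer octa-aldehyde
Product: 17 pentamer octaphenol tetramethyl ether, via pentamer octaformate 16 (not isolated)
Conditions: mCPBA (dried, 14 equiv), CH2Cl2, 0 °C to 40 °C; aq. Na2S2O3 wash; then HCl in MeOH (0.1 M), argon, rt
Reagents that add atoms: 3-chloroperoxybenzoic acid (mCPBA), O=C(OO)c1cccc(Cl)c1
Why: Each formyl group adds the peracid to give a Criegee adduct, the aryl group migrates from carbon to oxygen as 3-chlorobenzoate leaves, and the resulting aryl formate is cleaved by acidic methanolysis after the excess oxidant has been reduced. The closest known reaction is the Baeyer–Villiger (Dakin-type) oxidation of ortho-alkoxy and ortho-aryloxy benzaldehydes with mCPBA, applied here to eight formyl groups of one substrate. No ring is closed and no stereocentre is formed. The selectivity needed is aryl over hydride migration in every Criegee adduct, and it is secured by the ortho aryloxy oxygen, whose lone pair stabilises the electron-deficient migrating carbon. Each formyl group converted to formyloxy removes an acceptor from its ring, so the second migration on that ring should be easier than the first. Keeping the phenols masked as formates until the peracid is gone protects the electron-rich product and ring E from over-oxidation to quinones.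

Step 14
Reactants: 17 pentamer octaphenol tetramethyl ether
Product: 18 target CNP0308003.0 (pentamer dodecaphenol)
Conditions: BBr3 (20 equiv), CH2Cl2, −78 °C to rt; then ice-water, argon
Reagents that add atoms: none
Why: Lewis-acid ether cleavage, in which BBr3 coordinates each methoxy oxygen and bromide attacks the methyl carbon, whereas the diaryl ether carbons cannot undergo this substitution, the large excess allowing for the eight phenols that first form borates.

**Compound list**

1 | 4-fluoro-3,5-dimethylphenol | Cc1cc(O)cc(C)c1F | starting material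
2 | 4-fluoro-3,5-dimethylphenyl acetate | CC(=O)Oc1cc(C)c(F)c(C)c1 | intermediate
3 | 3,5-bis(dibromomethyl)-4-fluorophenyl acetate | CC(=O)Oc1cc(C(Br)Br)c(F)c(C(Br)Br)c1 | intermediate
4 | 4-fluoro-3,5-diformylphenyl acetate | CC(=O)Oc1cc(C=O)c(F)c(C=O)c1 | intermediate (not isolated)
5 | 2-fluoro-5-hydroxybenzene-1,3-dicarbaldehyde | Oc1cc(C=O)c(F)c(C=O)c1 | intermediate
6 | 2-fluoro-5-methoxybenzene-1,3-dicarbaldehyde (ring A monomer) | COc1cc(C=O)c(F)c(C=O)c1 | intermediate
7 | 5-(allyloxy)-2-fluorobenzene-1,3-dicarbaldehyde (monomer for rings B, C and D) | C=CCOc1cc(C=O)c(F)c(C=O)c1 | intermediate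
8 | 3,4,5-trimethoxyphenol (ring E) | COc1cc(O)cc(OC)c1OC | starting material
9 | 5-(allyloxy)-2-(3,4,5-trimethoxyphenoxy)benzene-1,3-dicarbaldehyde (E–D dimer) | C=CCOc1cc(C=O)c(Oc2cc(OC)c(OC)c(OC)c2)c(C=O)c1 | intermediate
10 | 5-hydroxy-2-(3,4,5-trimethoxyphenoxy)benzene-1,3-dicarbaldehyde (E–D dimer phenol) | Oc1cc(C=O)c(Oc2cc(OC)c(OC)c(OC)c2)c(C=O)c1 | intermediate
11 | E–D–C trimer allyl ether, tetra-aldehyde | C=CCOc1cc(C=O)c(Oc2cc(C=O)c(Oc3cc(OC)c(OC)c(OC)c3)c(C=O)c2)c(C=O)c1 | intermediate
12 | E–D–C trimer phenol, tetra-aldehyde | Oc1cc(C=O)c(Oc2cc(C=O)c(Oc3cc(OC)c(OC)c(OC)c3)c(C=O)c2)c(C=O)c1 | intermediate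
13 | E–D–C–B tetramer allyl ether, hexa-aldehyde | C=CCOc1cc(C=O)c(Oc2cc(C=O)c(Oc3cc(C=O)c(Oc4cc(OC)c(OC)c(OC)c4)c(C=O)c3)c(C=O)c2)c(C=O)c1 | intermediate
14 | E–D–C–B tetramer phenol, hexa-aldehyde | Oc1cc(C=O)c(Oc2cc(C=O)c(Oc3cc(C=O)c(Oc4cc(OC)c(OC)c(OC)c4)c(C=O)c3)c(C=O)c2)c(C=O)c1 | intermediate
15 | pentamer octa-aldehyde (ring A 4-methoxy-2,6-diformylphenoxy; rings B–D 3,5-diformyl-1,4-dioxy; ring E 3,4,5-trimethoxyphenyl) | COc1cc(C=O)c(Oc2cc(C=O)c(Oc3cc(C=O)c(Oc4cc(C=O)c(Oc5cc(OC)c(OC)c(OC)c5)c(C=O)c4)c(C=O)c3)c(C=O)c2)c(C=O)c1 | intermediate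
16 | pentamer octaformate (each CHO of 15 replaced by OCHO) | COc1cc(OC=O)c(Oc2cc(OC=O)c(Oc3cc(OC=O)c(Oc4cc(OC=O)c(Oc5cc(OC)c(OC)c(OC)c5)c(OC=O)c4)c(OC=O)c3)c(OC=O)c2)c(OC=O)c1 | intermediate (not isolated)
17 | pentamer octaphenol tetramethyl ether | COc1cc(O)c(Oc2cc(O)c(Oc3cc(O)c(Oc4cc(O)c(Oc5cc(OC)c(OC)c(OC)c5)c(O)c4)c(O)c3)c(O)c2)c(O)c1 | intermediate
18 | CNP0308003.0, pentamer dodecaphenol (achiral) | Oc1cc(O)c(Oc2cc(O)c(Oc3cc(O)c(Oc4cc(O)c(Oc5cc(O)c(O)c(O)c5)c(O)c4)c(O)c3)c(O)c2)c(O)c1 | target

**Step count and risks**

Total step count: 14. Longest linear sequence: 13 steps (steps 1, 2, 3, 5, 6, 7, 8, 9, 10, 11, 12, 13, 14); step 4 is the only branch.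

Steps most likely to fail:

Step 13. Three processes could defeat the global oxidation. Hydride rather than aryl migration may occur in the Criegee adducts of formyl groups whose ring still carries a second, unconverted formyl group, which would leave carboxylic acids. Conversion may stall at mixed aldehyde/formate stages. The peracid may attack ring E, or phenols set free by premature formate hydrolysis. The fallback removes the hydride-migration channel by changing the oxidation level, and sets out from 15. Eightfold addition of MeMgBr (THF, −78 °C) should give the pentamer octakis(1-hydroxyethyl) compound F1 as a mixture of diastereomers. Oxidation with Dess–Martin periodinane (CH2Cl2, rt) should give the pentamer octa-acetyl compound F2. Baeyer–Villiger oxidation of these aryl methyl ketones (mCPBA, cat. CF3CO2H, CH2Cl2), in which only aryl migration competes with the poorly migrating methyl group, should give the pentamer octa-acetate F3. Methanolysis (HCl in MeOH, argon) returns the route at 17.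

Step 12. The hexaformyl phenoxide of 14 is weakly nucleophilic and may be poorly soluble, so substitution may be slow. Aryloxide exchange at the formyl-activated ether carbons already in the chain (trans-etherification) and carbonate-induced aldehyde degradation could then compete and scramble chain length. The fallback switches off that activation during the coupling, and sets out from 14. Acetalisation (trimethyl orthoformate, MeOH, cat. p-toluenesulfonic acid) should give the tetramer phenol hexakis(dimethyl acetal) F4. Its phenoxide is more nucleophilic and its internal ether carbons are no longer SNAr-active. Coupling with 6 (Cs2CO3, DMF, 50 °C) should give the pentamer dialdehyde hexakis(dimethyl acetal) F5. Aqueous HCl in THF then unmasks the six aldehydes and returns the route at 15.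

Step 14. Demethylation may stop short because partly cleaved polyborates precipitate from CH2Cl2, and the free dodecaphenol may degrade oxidatively during aqueous work-up and chromatography. The fallback isolates the product through a stable derivative instead of as the free phenol, and sets out from 17. After the BBr3 treatment and a methanol quench under argon, the crude material is acetylated directly (Ac2O, pyridine, DMAP) to the pentamer dodeca-acetate F6. This can be purified on silica and separated from under-demethylated material, which can be resubmitted. Acidic methanolysis (HCl in MeOH, argon, rt) followed by evaporation returns the route at 18.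

**Further compounds**

F1 | step 13 | pentamer octakis(1-hydroxyethyl) tetramethyl ether (mixture of diastereomers) | COc1cc(C(C)O)c(Oc2cc(C(C)O)c(Oc3cc(C(C)O)c(Oc4cc(C(C)O)c(Oc5cc(OC)c(OC)c(OC)c5)c(C(C)O)c4)c(C(C)O)c3)c(C(C)O)c2)c(C(C)O)c1
F2 | step 13 | pentamer octa-acetyl tetramethyl ether | COc1cc(C(C)=O)c(Oc2cc(C(C)=O)c(Oc3cc(C(C)=O)c(Oc4cc(C(C)=O)c(Oc5cc(OC)c(OC)c(OC)c5)c(C(C)=O)c4)c(C(C)=O)c3)c(C(C)=O)c2)c(C(C)=O)c1
F3 | step 13 | pentamer octa-acetate tetramethyl ether | COc1cc(OC(C)=O)c(Oc2cc(OC(C)=O)c(Oc3cc(OC(C)=O)c(Oc4cc(OC(C)=O)c(Oc5cc(OC)c(OC)c(OC)c5)c(OC(C)=O)c4)c(OC(C)=O)c3)c(OC(C)=O)c2)c(OC(C)=O)c1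
F4 | step 12 | E–D–C–B tetramer phenol hexakis(dimethyl acetal) | Oc1cc(C(OC)OC)c(Oc2cc(C(OC)OC)c(Oc3cc(C(OC)OC)c(Oc4cc(OC)c(OC)c(OC)c4)c(C(OC)OC)c3)c(C(OC)OC)c2)c(C(OC)OC)c1
F5 | step 12 | pentamer ring A dialdehyde with rings B–D as hexakis(dimethyl acetal) | COc1cc(C=O)c(Oc2cc(C(OC)OC)c(Oc3cc(C(OC)OC)c(Oc4cc(C(OC)OC)c(Oc5cc(OC)c(OC)c(OC)c5)c(C(OC)OC)c4)c(C(OC)OC)c3)c(C(OC)OC)c2)c(C=O)c1
F6 | step 14 | pentamer dodeca-acetate of the target | CC(=O)Oc1cc(OC(C)=O)c(Oc2cc(OC(C)=O)c(Oc3cc(OC(C)=O)c(Oc4cc(OC(C)=O)c(Oc5cc(OC(C)=O)c(OC(C)=O)c(OC(C)=O)c5)c(OC(C)=O)c4)c(OC(C)=O)c3)c(OC(C)=O)c2)c(OC(C)=O)c1
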